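The north run was impossible as a plain chain of exchanges. Complex with four exchanged and complex with two exchanged together stood at 64.6%, 68.2% and 65.9% at 1.04 d, 2.00 d and 4.00 d, while complex with two exchanged alone fell from 41.9% to 15.9%. So I took the missing part, 34.1% or a third, as a dead end and not as a queue feeding the chain.

all flasks: starting complex 0.050 M

| flask | incoming ligand | leaving ligand | remark | time |
|---|---|---|---|---|
| north-east | 0.015 M | 0.025 M | run made earlier |  |
| north | 0.15 M | 0.025 M | run made earlier |  |
| spring | 0.200 M | 0.0250 M |  | 4.0 d |
| summer | 0.0250 M | 0.0250 M |  | 4.0 d |

| run | time / d | complex with four exchanged / % | complex with two exchanged / % |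
|---|---|---|---|
| north-east | 0.333 | 0.1 | 1.3 |
| north-east | 0.625 | 0 | 2.5 |
| north-east | 1.04 | 0 | 2.0 |
| north-east | 2.00 | 1.0 | 4.7 |
| north-east | 4.00 | 2.5 | 3.0 |
| north | 0.333 | 4.8 | 40.8 |
| north | 0.625 | 14.1 | 44.1 |
| north | 1.04 | 22.7 | 41.9 |
| north | 2.00 | 38.8 | 29.4 |
| north | 4.00 | 50.0 | 15.9 |

(readings scatter by 1 percentage point)

1. which of these holds the largest part of the starting complex at the end of spring (starting complex / complex with two exchanged / complex with three exchanged / complex with one exchanged / complex with four exchanged)
2. which of these holds the largest part of the starting complex at the end of summer (starting complex / complex with two exchanged / complex with three exchanged / complex with one exchanged / complex with four exchanged)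
3. how much complex with four exchanged is there at the end of spring, in percent of the starting complex charged



I ran spring in slow motion. In the first instants starting complex stood at a fork: one exchange, which needs incoming ligand, or the dead end, which I assumed does not. The odds of loss then vary inversely with the incoming charge, so north gives 0.0776 M, the break-even charge, the amount of incoming ligand at which each branch takes half, a selectivity factor in concentration units, for leaving ligand charged at 0.025 M. The lost share is this charge over itself plus the incoming charge: 28.0% for spring, leaving 72.0%.

For the middle I went by the north run, where the survivors gathered as complex with two exchanged, with a highest reading of 44.1% at 0.625 d; there the step out of it looked like the rate-limiting step. Spring's 4.00 equivalents cover the 2.88 that I reckoned the survivors need for four exchanges each.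

At the end, complex with four exchanged holds the survivors minus what still waits. At 4.00 d the north run had 24.1% of its read survivors waiting as complex with two exchanged, and spring was charged with more incoming ligand than north, so I put complex with four exchanged in spring between 54.6% and 72.0%, ahead of complex with two exchanged. For summer I reckoned 75.6% lost and called an exchanged form the leader, not starting complex.

The forecast said complex with four exchanged for spring, starting complex for summer and 70% of complex with four exchanged, holding that the “incoming ligand acts as the limit on exchange”; on summer I parted from it.

Spring ended with 66.9% of complex with four exchanged, and summer's leader among the forms asked was complex with one exchanged, at 19.9%.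

    starting complex + incoming ligand → leaving ligand + complex with one exchanged (k = 0.0787 M⁻¹ min⁻¹)
    complex with one exchanged + incoming ligand → leaving ligand + complex with two exchanged (k = 0.0267 M⁻¹ min⁻¹)
    complex with two exchanged + incoming ligand → leaving ligand + complex with three exchanged (k = 0.00578 M⁻¹ min⁻¹)
    complex with three exchanged + incoming ligand → leaving ligand + complex with four exchanged (k = 0.179 M⁻¹ min⁻¹)
    leaving ligand + starting complex → side product (k = 0.117 M⁻¹ min⁻¹)

The dead end was the side product, which held 26.4% in spring against my 28.0%. For the neighbouring flask, spring with 0.050 M of incoming ligand, the break-even charge gives 60.8% lost, and that flask held 53.5% as side product.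

The numbers in the tables are calculated for an exercise, noise included.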